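**Plan**

- The target is epicatechin-(4β→6)-epiafzelechin-(4β→8)-epicatechin-(4β→6)-epicatechin (first to fourth unit from the top, all 2R,3R, every interflavan bond 3,4-trans). The retrosynthesis cuts the three C4–aryl bonds (third→fourth unit first, then second→third, then first→second), then the C4–C4a and O1–C8a bonds of the pyran ring in the fourth unit and likewise in the second.
- Enabling feature: in ring A of the fourth unit the ether oxygens at C5 and C7 are both meta to C8a, so a C8a–F bond accepts SNAr, and the future C4a lies between that fluorine and an ether, where an aryllithium is stabilised. The chain O1–C2–C3–C4 of the pyran ring is the atom sequence of an oxetane, so opening a cis-oxetane at its CH2 with the aryllithium frees the ring oxygen as the alkoxide that closes on C8a.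
- Forward: Evans syn-glycolate aldol → 1,3-diol → cis-(2R,3R)-oxetane; 1,3,5-trifluorobenzene → symmetric dibromo-fluoro-bis(benzyloxy)benzene. A one-flask annulation builds the pyran ring of the fourth unit (step 8) and of the second unit (step 13), and the second bromine of the arene stays as the C8 cap that forces the later couplings to C6.
- The first and third units come from (−)-epicatechin. The chain is joined first + second, then + third, then + fourth unit by Friedel–Crafts couplings with alternating thioether (I2/Ag2O) and 2-ethoxyethyl ether (BF3·OEt2) activation, and one hydrogenolysis removes seventeen benzyl groups and four bromines.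
- Stereochemistry: C2/C3 of the second and fourth units come from the auxiliary-controlled aldol and pass unchanged through oxetane and annulation. C2/C3 of the first and third units come from the chiral pool, and each C4 is set by attack of the arene trans to the C3 substituent.

Key step: step 8

Remark: compounds 1, 2, 4, 10, 16 and 24 are taken as commercial, and the 3-OH groups of the first and third units are carried free because C-alkylation of ring A is expected to outrun O-alkylation.

**Route**

Step 1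
Reactants: 1 (S)-4-benzyloxazolidin-2-one, 2 2-(benzyloxy)acetyl chloride
Product: 3 (S)-4-benzyl-3-[2-(benzyloxy)acetyl]oxazolidin-2-one
Conditions: Et3N, DMAP (cat.), CH2Cl2, 0 °C → rt
Reagents that add atoms: none
Why: DMAP-catalysed N-acylation of the oxazolidinone by the acid chloride should install the glycolate unit that supplies C3 and C4 of the flavan.

Step 2
Reactants: 3 glycolate imide, 4 3,4-bis(benzyloxy)benzaldehyde
Product: 6 (S)-4-benzyl-3-[(2S,3R)-2-(benzyloxy)-3-[3,4-bis(benzyloxy)phenyl]-3-hydroxypropanoyl]oxazolidin-2-one, via boron enolate 5 (not isolated)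
Conditions: Bu2BOTf, Et3N, CH2Cl2, −78 → 0 °C; then 4, −78 → 0 °C; H2O2, pH 7 buffer, MeOH
Reagents that add atoms: none
Why: In this Evans syn-aldol the (Z)-boron enolate should react through a closed Zimmerman–Traxler chair on the face away from the benzyl group of the auxiliary, which sets the 2S and 3R centres (the future C3 and C2 of the fourth unit) in the syn relationship.

Step 3
Reactants: 6 aldol adduct
Product: 7 (1R,2R)-2-(benzyloxy)-1-[3,4-bis(benzyloxy)phenyl]propane-1,3-diol
Conditions: LiBH4, MeOH (1 equiv), THF, 0 °C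
Reagents that add atoms: none
Why: Reductive cleavage of the imide by borohydride should give the primary alcohol and return the auxiliary without touching either stereocentre.

Step 4
Reactants: 7 diol
Product: 8 (2R,3R)-2-(benzyloxy)-3-[3,4-bis(benzyloxy)phenyl]-3-hydroxypropyl 4-methylbenzenesulfonate
Conditions: TsCl (1.05 equiv), pyridine, CH2Cl2, 0 °C
Reagents that add atoms: 4-methylbenzenesulfonyl chloride (TsCl), Cc1ccc(cc1)S(Cl)(=O)=O
Why: Selective sulfonylation should take the unhindered primary hydroxyl in preference to the secondary benzylic one.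

Step 5
Reactants: 8 tosylate
Product: 9 (2R,3R)-3-(benzyloxy)-2-[3,4-bis(benzyloxy)phenyl]oxetane (cis)
Conditions: NaH, THF, 0 °C → rt
Reagents that add atoms: none
Why: Intramolecular Williamson etherification (4-exo-tet) of the benzylic alkoxide on the primary tosylate should close the oxetane with retention at both stereocentres, so the syn relationship becomes the cis ring.

Step 6
Reactants: 10 1,3,5-trifluorobenzene
Product: 11 1,3-bis(benzyloxy)-5-fluorobenzene
Conditions: BnOH (2.2 equiv), NaH, NMP, 0 → 100 °C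
Reagents that add atoms: benzyl alcohol, OCc1ccccc1
Why: Twofold SNAr by benzyloxide on the trifluoroarene should stop at the difunctional stage by stoichiometry, since each alkoxy group introduced slows the next substitution.

Step 7
Reactants: 11 fluoro diether
Product: 12 1,5-bis(benzyloxy)-2,4-dibromo-3-fluorobenzene
Conditions: NBS (2.1 equiv), DMF, 0 °C → rt
Reagents that add atoms: N-bromosuccinimide (NBS), O=C1CCC(=O)N1Br
Why: Electrophilic aromatic bromination should go to the two equivalent positions that are para to one benzyloxy group and ortho to the other, not to the crowded position between the two ethers, which gives the symmetric dibromide.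

Step 8
Reactants: 12 dibromofluoroarene, 9 cis-oxetane
Product: 15 (2R,3R)-3,5,7-tris(benzyloxy)-2-[3,4-bis(benzyloxy)phenyl]-8-bromochromane (fourth unit), via aryllithium 13 (not isolated), via open-chain alkoxide 14 (not isolated)
Conditions: n-BuLi (1.0 equiv), THF, −78 °C; then 9, BF3·OEt2, −78 °C; then t-BuOK, DMPU, −78 → 60 °C
Reagents that add atoms: none
Why: Proposed new method: bromine–lithium exchange on the symmetric dibromide 12 gives aryllithium 13, whose carbanion (the future C4a) sits between F and OBn, and under BF3 activation it should open oxetane 9 by SN2 attack at the unsubstituted ring CH2 (the future C4), a step driven by release of the four-ring strain that at the same time unmasks the ring oxygen as the C2 alkoxide 14; once t-BuOK has taken up the boron, this alkoxide adds to C8a and expels fluoride (intramolecular SNAr through a Meisenheimer adduct), which is feasible because the C5 and C7 benzyloxy groups are meta to C8a and the bromine is ortho to it. The closest known reaction types are the BF3-promoted opening of oxetanes by organolithium reagents and the base-mediated SNAr closure of 3-(2-fluoroaryl)propanols to chromans, and their union in one flask as a chroman annulation of an o-fluoroaryllithium with an oxetane is the untested part. The pyran ring closes in the 6-exo-trig mode at C8a. No new stereocentre is formed, because neither C–O bond at C2 nor at C3 of 9 is broken, so the cis-oxetane maps directly onto the 2,3-cis (epi) flavan. The step needs attack at CH2 and not at the benzylic C2 (secured by the SN2 preference for the primary carbon at −78 °C and by the β-benzyloxy group, which disfavours ionisation at C2), a single exchange (one equivalent of n-BuLi on two equivalent bromines) and closure on fluorine only (the sole halogen ortho to the side chain), and the untouched second bromine ends as the C8 cap.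

Step 9
Reactants: 3 glycolate imide, 16 4-(benzyloxy)benzaldehyde
Product: 17 (S)-4-benzyl-3-[(2S,3R)-2-(benzyloxy)-3-[4-(benzyloxy)phenyl]-3-hydroxypropanoyl]oxazolidin-2-one
Conditions: Bu2BOTf, Et3N, CH2Cl2, −78 → 0 °C; then 16, −78 → 0 °C; H2O2, pH 7 buffer, MeOH
Reagents that add atoms: none
Why: The same Evans syn-aldol as in step 2, again through boron enolate 5 generated from 3 in the flask, should set the 2S and 3R centres (the future C3 and C2 of the second unit) under control of the auxiliary.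

Step 10
Reactants: 17 aldol adduct
Product: 18 (1R,2R)-2-(benzyloxy)-1-[4-(benzyloxy)phenyl]propane-1,3-diol
Conditions: LiBH4, MeOH (1 equiv), THF, 0 °C
Reagents that add atoms: none
Why: Reductive cleavage of the imide should give the 1,3-diol and return the auxiliary as in step 3.

Step 11
Reactants: 18 diol
Product: 19 (2R,3R)-2-(benzyloxy)-3-[4-(benzyloxy)phenyl]-3-hydroxypropyl 4-methylbenzenesulfonate
Conditions: TsCl (1.05 equiv), pyridine, CH2Cl2, 0 °C
Reagents that add atoms: 4-methylbenzenesulfonyl chloride (TsCl), Cc1ccc(cc1)S(Cl)(=O)=O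
Why: Selective sulfonylation of the primary hydroxyl should proceed as in step 4.

Step 12
Reactants: 19 tosylate
Product: 20 (2R,3R)-3-(benzyloxy)-2-[4-(benzyloxy)phenyl]oxetane (cis)
Conditions: NaH, THF, 0 °C → rt
Reagents that add atoms: none
Why: Intramolecular Williamson etherification (4-exo-tet) should close the cis-oxetane with retention at both centres as in step 5.

Step 13
Reactants: 12 dibromofluoroarene, 20 cis-oxetane
Product: 22 (2R,3R)-3,5,7-tris(benzyloxy)-2-[4-(benzyloxy)phenyl]-8-bromochromane, via open-chain alkoxide 21 (not isolated)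
Conditions: n-BuLi (1.0 equiv), THF, −78 °C; then 20, BF3·OEt2, −78 °C; then t-BuOK, DMPU, −78 → 60 °C
Reagents that add atoms: none
Why: Proposed new method: the same one-flask sequence as in step 8, in which aryllithium 13 is generated again from 12 and which is argued from the same mechanism (SN2 opening of the BF3-activated oxetane at its CH2 by the o-fluoroaryllithium, then addition–elimination of the freed C2 alkoxide at C8a–F, with organolithium/BF3 oxetane opening and SNAr chroman closure as the closest known reaction types), should carry C2 and C3 of 20 unchanged into the 8-bromo epiafzelechin skeleton.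

Step 14
Reactants: 22 bromo flavan
Product: 23 (2R,3R,4S)-3,5,7-tris(benzyloxy)-2-[4-(benzyloxy)phenyl]-8-bromo-4-(2-ethoxyethoxy)chromane (second unit)
Conditions: DDQ, 2-ethoxyethanol, CH2Cl2, rt
Reagents that add atoms: 2-ethoxyethanol, CCOCCO
Why: In this benzylic oxidation DDQ should abstract hydride from the C4 methylene activated by the ortho and para ether oxygens of ring A, and the alcohol should add to the cation on the face opposite to the C3 benzyloxy and C2 aryl groups, which gives the 4β ether.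

Step 15
Reactants: 24 (−)-epicatechin
Product: 25 (2R,3R)-5,7-bis(benzyloxy)-2-[3,4-bis(benzyloxy)phenyl]chroman-3-ol
Conditions: BnBr (4.4 equiv), K2CO3, DMF, rt
Reagents that add atoms: benzyl bromide, BrCc1ccccc1
Why: Williamson benzylation under carbonate conditions should take the four phenols and leave the less acidic secondary alcohol free.

Step 16
Reactants: 25 tetrabenzyl ether
Product: 26 (2R,3R,4S)-5,7-bis(benzyloxy)-2-[3,4-bis(benzyloxy)phenyl]-4-(2-ethoxyethoxy)chroman-3-ol
Conditions: DDQ, 2-ethoxyethanol, CH2Cl2, rt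
Reagents that add atoms: 2-ethoxyethanol, CCOCCO
Why: The same DDQ benzylic oxidation as in step 14 should give the C4 cation, which the alcohol traps trans to the C3 hydroxyl (4β).

Step 17
Reactants: 26 C4 ether
Product: 27 (2R,3S,4S)-5,7-bis(benzyloxy)-2-[3,4-bis(benzyloxy)phenyl]-4-[(2,6-dimethylphenyl)sulfanyl]chroman-3-ol (third unit)
Conditions: 2,6-dimethylbenzenethiol (3 equiv), BF3·OEt2, CH2Cl2, −78 °C
Reagents that add atoms: 2,6-dimethylbenzenethiol, Cc1cccc(C)c1S
Why: Lewis-acid-mediated SN1 exchange at C4 should replace the ether by the thiol, which is used in excess so that it outruns ring A of a second molecule, and attack trans to the C3 hydroxyl gives the 4β thioether.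

Step 18
Reactants: 26 C4 ether
Product: 28 (2R,3R,4S)-5,7-bis(benzyloxy)-2-[3,4-bis(benzyloxy)phenyl]-6,8-dibromo-4-(2-ethoxyethoxy)chroman-3-ol
Conditions: NBS (2.1 equiv), CH2Cl2, 0 °C
Reagents that add atoms: N-bromosuccinimide (NBS), O=C1CCC(=O)N1Br
Why: Electrophilic aromatic bromination should take both free positions of ring A (C8, then C6), so that this unit can no longer act as a nucleophile.

Step 19
Reactants: 28 dibromo ether
Product: 29 (2R,3S,4S)-5,7-bis(benzyloxy)-2-[3,4-bis(benzyloxy)phenyl]-6,8-dibromo-4-[(2,6-dimethylphenyl)sulfanyl]chroman-3-ol (first unit)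
Conditions: 2,6-dimethylbenzenethiol (3 equiv), BF3·OEt2, CH2Cl2, −78 → −30 °C
Reagents that add atoms: 2,6-dimethylbenzenethiol, Cc1cccc(C)c1S
Why: The same SN1 ether-to-thioether exchange as in step 17 should give the 4β thioether of the capped unit.

Step 20
Reactants: 29 first-unit thioether, 23 second-unit ether
Product: 30 6,8-dibromo-5,7,3′,4′-tetra-O-benzylepicatechin-(4β→6)-[8-bromo-3,5,7,4′-tetra-O-benzyl-4β-(2-ethoxyethoxy)epiafzelechin] (protected dimer)
Conditions: I2, Ag2O, 4 Å molecular sieves, CH2Cl2, −78 → −30 °C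
Reagents that add atoms: none
Why: In this Friedel–Crafts alkylation the iodonium activation of sulfur should ionise C4 of 29 while the 2-ethoxyethyl ether of 23 stays intact, and C6 of 23 (its only free ring A position, C8 being brominated) should attack the cation trans to the C3 hydroxyl, which sets C4 of the first unit as 4β.

Step 21
Reactants: 30 protected dimer, 27 third-unit thioether
Product: 31 6,8-dibromo-5,7,3′,4′-tetra-O-benzylepicatechin-(4β→6)-(8-bromo-3,5,7,4′-tetra-O-benzylepiafzelechin)-(4β→8)-[5,7,3′,4′-tetra-O-benzyl-4β-(2,6-dimethylphenylsulfanyl)epicatechin] (protected trimer)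
Conditions: BF3·OEt2, 27 (2 equiv), CH2Cl2, −78 °C
Reagents that add atoms: none
Why: In this Friedel–Crafts alkylation BF3·OEt2 should ionise the C4 ether of the second unit while the thioether of 27 is inert to the hard Lewis acid, and C8 of 27, the more nucleophilic and less hindered of its two free positions, should attack trans to the C3 benzyloxy group, which sets C4 of the second unit as 4β.

Step 22
Reactants: 31 protected trimer, 15 fourth-unit bromo flavan
Product: 32 6,8-dibromo-5,7,3′,4′-tetra-O-benzylepicatechin-(4β→6)-(8-bromo-3,5,7,4′-tetra-O-benzylepiafzelechin)-(4β→8)-(5,7,3′,4′-tetra-O-benzylepicatechin)-(4β→6)-(8-bromo-3,5,7,3′,4′-penta-O-benzylepicatechin) (protected tetramer)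
Conditions: I2, Ag2O, 15 (2 equiv), 4 Å molecular sieves, CH2Cl2, −78 → −20 °C
Reagents that add atoms: none
Why: In this Friedel–Crafts alkylation the iodonium activation of the thioether should give the C4 cation of the third unit, and C6 of 15 (its only free ring A position, C8 carrying the bromine from step 8) should attack trans to the C3 hydroxyl, which sets C4 of the third unit as 4β.

Step 23
Reactants: 32 protected tetramer
Product: 33 epicatechin-(4β→6)-epiafzelechin-(4β→8)-epicatechin-(4β→6)-epicatechin (CNP0103636.1)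
Conditions: H2 (1 atm), Pd(OH)2/C, NaOAc, THF/MeOH/H2O, rt
Reagents that add atoms: none
Why: Catalytic hydrogenolysis should cleave all seventeen benzyl ethers and the four aryl C–Br bonds in one operation, the acetate buffering the HBr so that the acid-labile interflavan bonds survive, and no stereocentre is touched.

**Compound list**

1 | (S)-4-benzyloxazolidin-2-one | O=C1N[C@@H](Cc2ccccc2)CO1 | starting material
2 | 2-(benzyloxy)acetyl chloride | O=C(Cl)COCc1ccccc1 | starting material
3 | (S)-4-benzyl-3-[2-(benzyloxy)acetyl]oxazolidin-2-one | O=C(COCc1ccccc1)N1[C@@H](Cc2ccccc2)COC1=O | intermediate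
4 | 3,4-bis(benzyloxy)benzaldehyde | O=Cc1ccc(OCc2ccccc2)c(OCc2ccccc2)c1 | starting material
5 | (Z)-dibutylboron enolate of 3 | CCCCB(CCCC)O/C(=C\OCc1ccccc1)N1[C@@H](Cc2ccccc2)COC1=O | intermediate
6 | (S)-4-benzyl-3-[(2S,3R)-2-(benzyloxy)-3-[3,4-bis(benzyloxy)phenyl]-3-hydroxypropanoyl]oxazolidin-2-one | O=C([C@@H](OCc1ccccc1)[C@H](O)c1ccc(OCc2ccccc2)c(OCc2ccccc2)c1)N1[C@@H](Cc2ccccc2)COC1=O | intermediate
7 | (1R,2R)-2-(benzyloxy)-1-[3,4-bis(benzyloxy)phenyl]propane-1,3-diol | OC[C@@H](OCc1ccccc1)[C@H](O)c1ccc(OCc2ccccc2)c(OCc2ccccc2)c1 | intermediate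
8 | (2R,3R)-2-(benzyloxy)-3-[3,4-bis(benzyloxy)phenyl]-3-hydroxypropyl 4-methylbenzenesulfonate | Cc1ccc(cc1)S(=O)(=O)OC[C@@H](OCc1ccccc1)[C@H](O)c1ccc(OCc2ccccc2)c(OCc2ccccc2)c1 | intermediate
9 | (2R,3R)-3-(benzyloxy)-2-[3,4-bis(benzyloxy)phenyl]oxetane (cis) | C1[C@@H](OCc2ccccc2)[C@H](O1)c1ccc(OCc2ccccc2)c(OCc2ccccc2)c1 | intermediate
10 | 1,3,5-trifluorobenzene | Fc1cc(F)cc(F)c1 | starting material
11 | 1,3-bis(benzyloxy)-5-fluorobenzene | Fc1cc(OCc2ccccc2)cc(OCc2ccccc2)c1 | intermediate
12 | 1,5-bis(benzyloxy)-2,4-dibromo-3-fluorobenzene | Fc1c(Br)c(OCc2ccccc2)cc(OCc2ccccc2)c1Br | intermediate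
13 | [4,6-bis(benzyloxy)-3-bromo-2-fluorophenyl]lithium | [Li]c1c(F)c(Br)c(OCc2ccccc2)cc1OCc1ccccc1 | intermediate
14 | lithium (1R,2R)-2-(benzyloxy)-1-[3,4-bis(benzyloxy)phenyl]-3-[4,6-bis(benzyloxy)-3-bromo-2-fluorophenyl]propan-1-olate (present as its BF3 adduct) | Fc1c(Br)c(OCc2ccccc2)cc(OCc2ccccc2)c1C[C@@H](OCc1ccccc1)[C@H]([O-])c1ccc(OCc2ccccc2)c(OCc2ccccc2)c1.[Li+] | intermediate
15 | (2R,3R)-3,5,7-tris(benzyloxy)-2-[3,4-bis(benzyloxy)phenyl]-8-bromochromane (fourth unit) | C1[C@@H](OCc2ccccc2)[C@H](Oc2c1c(OCc1ccccc1)cc(OCc1ccccc1)c2Br)c1ccc(OCc2ccccc2)c(OCc2ccccc2)c1 | intermediate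
16 | 4-(benzyloxy)benzaldehyde | O=Cc1ccc(OCc2ccccc2)cc1 | starting material
17 | (S)-4-benzyl-3-[(2S,3R)-2-(benzyloxy)-3-[4-(benzyloxy)phenyl]-3-hydroxypropanoyl]oxazolidin-2-one | O=C([C@@H](OCc1ccccc1)[C@H](O)c1ccc(OCc2ccccc2)cc1)N1[C@@H](Cc2ccccc2)COC1=O | intermediate
18 | (1R,2R)-2-(benzyloxy)-1-[4-(benzyloxy)phenyl]propane-1,3-diol | OC[C@@H](OCc1ccccc1)[C@H](O)c1ccc(OCc2ccccc2)cc1 | intermediate
19 | (2R,3R)-2-(benzyloxy)-3-[4-(benzyloxy)phenyl]-3-hydroxypropyl 4-methylbenzenesulfonate | Cc1ccc(cc1)S(=O)(=O)OC[C@@H](OCc1ccccc1)[C@H](O)c1ccc(OCc2ccccc2)cc1 | intermediate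
20 | (2R,3R)-3-(benzyloxy)-2-[4-(benzyloxy)phenyl]oxetane (cis) | C1[C@@H](OCc2ccccc2)[C@H](O1)c1ccc(OCc2ccccc2)cc1 | intermediate
21 | lithium (1R,2R)-2-(benzyloxy)-1-[4-(benzyloxy)phenyl]-3-[4,6-bis(benzyloxy)-3-bromo-2-fluorophenyl]propan-1-olate (present as its BF3 adduct) | Fc1c(Br)c(OCc2ccccc2)cc(OCc2ccccc2)c1C[C@@H](OCc1ccccc1)[C@H]([O-])c1ccc(OCc2ccccc2)cc1.[Li+] | intermediate
22 | (2R,3R)-3,5,7-tris(benzyloxy)-2-[4-(benzyloxy)phenyl]-8-bromochromane | C1[C@@H](OCc2ccccc2)[C@H](Oc2c1c(OCc1ccccc1)cc(OCc1ccccc1)c2Br)c1ccc(OCc2ccccc2)cc1 | intermediate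
23 | (2R,3R,4S)-3,5,7-tris(benzyloxy)-2-[4-(benzyloxy)phenyl]-8-bromo-4-(2-ethoxyethoxy)chromane (second unit) | CCOCCO[C@@H]1[C@@H](OCc2ccccc2)[C@H](Oc2c1c(OCc1ccccc1)cc(OCc1ccccc1)c2Br)c1ccc(OCc2ccccc2)cc1 | intermediate
24 | (−)-epicatechin, (2R,3R)-2-(3,4-dihydroxyphenyl)chromane-3,5,7-triol | C1[C@@H](O)[C@H](Oc2cc(O)cc(O)c21)c1ccc(O)c(O)c1 | starting material
25 | (2R,3R)-5,7-bis(benzyloxy)-2-[3,4-bis(benzyloxy)phenyl]chroman-3-ol | C1[C@@H](O)[C@H](Oc2cc(OCc3ccccc3)cc(OCc3ccccc3)c21)c1ccc(OCc2ccccc2)c(OCc2ccccc2)c1 | intermediate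
26 | (2R,3R,4S)-5,7-bis(benzyloxy)-2-[3,4-bis(benzyloxy)phenyl]-4-(2-ethoxyethoxy)chroman-3-ol | CCOCCO[C@@H]1[C@@H](O)[C@H](Oc2cc(OCc3ccccc3)cc(OCc3ccccc3)c21)c1ccc(OCc2ccccc2)c(OCc2ccccc2)c1 | intermediate
27 | (2R,3S,4S)-5,7-bis(benzyloxy)-2-[3,4-bis(benzyloxy)phenyl]-4-[(2,6-dimethylphenyl)sulfanyl]chroman-3-ol (third unit) | Cc1cccc(C)c1S[C@@H]1[C@@H](O)[C@H](Oc2cc(OCc3ccccc3)cc(OCc3ccccc3)c21)c1ccc(OCc2ccccc2)c(OCc2ccccc2)c1 | intermediate
28 | (2R,3R,4S)-5,7-bis(benzyloxy)-2-[3,4-bis(benzyloxy)phenyl]-6,8-dibromo-4-(2-ethoxyethoxy)chroman-3-ol | CCOCCO[C@@H]1[C@@H](O)[C@H](Oc2c(Br)c(OCc3ccccc3)c(Br)c(OCc3ccccc3)c21)c1ccc(OCc2ccccc2)c(OCc2ccccc2)c1 | intermediate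
29 | (2R,3S,4S)-5,7-bis(benzyloxy)-2-[3,4-bis(benzyloxy)phenyl]-6,8-dibromo-4-[(2,6-dimethylphenyl)sulfanyl]chroman-3-ol (first unit) | Cc1cccc(C)c1S[C@@H]1[C@@H](O)[C@H](Oc2c(Br)c(OCc3ccccc3)c(Br)c(OCc3ccccc3)c21)c1ccc(OCc2ccccc2)c(OCc2ccccc2)c1 | intermediate
30 | 6,8-dibromo-5,7,3′,4′-tetra-O-benzylepicatechin-(4β→6)-[8-bromo-3,5,7,4′-tetra-O-benzyl-4β-(2-ethoxyethoxy)epiafzelechin] (protected dimer) | C(c1ccccc1)Oc1ccc([C@H]2Oc3c(Br)c(OCc4ccccc4)c([C@H]4c5c(OCc6ccccc6)c(Br)c(OCc6ccccc6)c(Br)c5O[C@H](c5ccc(OCc6ccccc6)c(OCc6ccccc6)c5)[C@@H]4O)c(OCc4ccccc4)c3[C@H](OCCOCC)[C@H]2OCc2ccccc2)cc1 | intermediate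
31 | 6,8-dibromo-5,7,3′,4′-tetra-O-benzylepicatechin-(4β→6)-(8-bromo-3,5,7,4′-tetra-O-benzylepiafzelechin)-(4β→8)-[5,7,3′,4′-tetra-O-benzyl-4β-(2,6-dimethylphenylsulfanyl)epicatechin] (protected trimer) | C(c1ccccc1)Oc1ccc([C@H]2Oc3c(Br)c(OCc4ccccc4)c([C@H]4c5c(OCc6ccccc6)c(Br)c(OCc6ccccc6)c(Br)c5O[C@H](c5ccc(OCc6ccccc6)c(OCc6ccccc6)c5)[C@@H]4O)c(OCc4ccccc4)c3[C@H](c4c(OCc5ccccc5)cc(OCc5ccccc5)c5c4O[C@H](c4ccc(OCc6ccccc6)c(OCc6ccccc6)c4)[C@H](O)[C@H]5Sc4c(C)cccc4C)[C@H]2OCc2ccccc2)cc1 | intermediate
32 | 6,8-dibromo-5,7,3′,4′-tetra-O-benzylepicatechin-(4β→6)-(8-bromo-3,5,7,4′-tetra-O-benzylepiafzelechin)-(4β→8)-(5,7,3′,4′-tetra-O-benzylepicatechin)-(4β→6)-(8-bromo-3,5,7,3′,4′-penta-O-benzylepicatechin) (protected tetramer) | C(c1ccccc1)Oc1ccc([C@H]2Oc3c(Br)c(OCc4ccccc4)c([C@H]4c5c(OCc6ccccc6)c(Br)c(OCc6ccccc6)c(Br)c5O[C@H](c5ccc(OCc6ccccc6)c(OCc6ccccc6)c5)[C@@H]4O)c(OCc4ccccc4)c3[C@H](c4c(OCc5ccccc5)cc(OCc5ccccc5)c5c4O[C@H](c4ccc(OCc6ccccc6)c(OCc6ccccc6)c4)[C@H](O)[C@H]5c4c(OCc5ccccc5)c(Br)c5c(c4OCc4ccccc4)C[C@@H](OCc4ccccc4)[C@@H](c4ccc(OCc6ccccc6)c(OCc6ccccc6)c4)O5)[C@H]2OCc2ccccc2)cc1 | intermediate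
33 | epicatechin-(4β→6)-epiafzelechin-(4β→8)-epicatechin-(4β→6)-epicatechin (CNP0103636.1) | Oc1ccc([C@H]2Oc3cc(O)c([C@H]4c5c(O)cc(O)cc5O[C@H](c5ccc(O)c(O)c5)[C@@H]4O)c(O)c3[C@H](c3c(O)cc(O)c4c3O[C@H](c3ccc(O)c(O)c3)[C@H](O)[C@H]4c3c(O)cc4c(c3O)C[C@@H](O)[C@@H](c3ccc(O)c(O)c3)O4)[C@H]2O)cc1 | target

**Step count and risks**

Total step count: 23. Longest linear sequence: 11 steps (steps 1, 9, 10, 11, 12, 13, 14, 20, 21, 22, 23).

Steps most likely to fail:

1. Step 8 (proposed new method). The BF3-bound oxetane may ionise at its benzylic C2–O bond before the aryllithium arrives, which would erode the configuration at C2 or form the C–C bond at the wrong carbon. The aryllithium may lose LiF to an aryne on warming, and the ring closure may stall because the alkoxide stays bound to boron. The fallback takes the fourth unit from the chiral pool by known chemistry. It sets out from 25, whose secondary alcohol is benzylated (NaH, BnBr, DMF) to (2R,3R)-3,5,7-tris(benzyloxy)-2-[3,4-bis(benzyloxy)phenyl]chromane F1. Electrophilic bromination of F1 (NBS, 1 equiv, CH2Cl2, −10 °C), which is expected at the more reactive C8, comes back to the route at 15.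

2. Step 13 (proposed new method). The same processes apply, and the 4-benzyloxyphenyl group stabilises a benzylic cation at C2 of 20 at least as well as the catechol ether does in 9. The fallback separates the two bond formations and avoids the boron Lewis acid, using known reaction types. It sets out from 12 and 20: bromine–magnesium exchange (i-PrMgCl·LiCl, THF, −20 °C) gives [4,6-bis(benzyloxy)-3-bromo-2-fluorophenyl]magnesium chloride F2. CuI-catalysed opening of 20 at its CH2 and aqueous work-up give the isolated (1R,2R)-2-(benzyloxy)-1-[4-(benzyloxy)phenyl]-3-[4,6-bis(benzyloxy)-3-bromo-2-fluorophenyl]propan-1-ol F3. A separate intramolecular SNAr (NaH, DMF, 60 °C) then comes back to the route at 22.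

3. Step 22. Attack of the hindered, bromine-deactivated C6 of 15 on the bulky trimer cation may be slow, so that iodination or self-alkylation at the free C6 position of the third unit, or decay of the cation, takes over. The fallback changes the order of union so that the hindered 4→6 bond is made between monomers. It sets out from 27, which is added slowly to an excess of 15 (I2, Ag2O, CH2Cl2, −78 °C), so that its steady concentration stays low and self-alkylation is held back. This should give the dimer 5,7,3′,4′-tetra-O-benzylepicatechin-(4β→6)-(8-bromo-3,5,7,3′,4′-penta-O-benzylepicatechin) F4, which keeps C8 of the third unit free. F4 then takes the place of 27 in the BF3·OEt2 coupling with 30 (attack through C8 of the third unit), which comes back to the route at 32.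

Further compounds
F1 | step 8 | (2R,3R)-3,5,7-tris(benzyloxy)-2-[3,4-bis(benzyloxy)phenyl]chromane | C1[C@@H](OCc2ccccc2)[C@H](Oc2cc(OCc3ccccc3)cc(OCc3ccccc3)c21)c1ccc(OCc2ccccc2)c(OCc2ccccc2)c1
F2 | step 13 | [4,6-bis(benzyloxy)-3-bromo-2-fluorophenyl]magnesium chloride | Cl[Mg]c1c(F)c(Br)c(OCc2ccccc2)cc1OCc1ccccc1
F3 | step 13 | (1R,2R)-2-(benzyloxy)-1-[4-(benzyloxy)phenyl]-3-[4,6-bis(benzyloxy)-3-bromo-2-fluorophenyl]propan-1-ol | Fc1c(Br)c(OCc2ccccc2)cc(OCc2ccccc2)c1C[C@@H](OCc1ccccc1)[C@H](O)c1ccc(OCc2ccccc2)cc1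
F4 | step 22 | 5,7,3′,4′-tetra-O-benzylepicatechin-(4β→6)-(8-bromo-3,5,7,3′,4′-penta-O-benzylepicatechin) | c1c(OCc2ccccc2)cc(OCc2ccccc2)c2c1O[C@H](c1ccc(OCc3ccccc3)c(OCc3ccccc3)c1)[C@H](O)[C@H]2c1c(OCc2ccccc2)c(Br)c2c(c1OCc1ccccc1)C[C@@H](OCc1ccccc1)[C@@H](c1ccc(OCc3ccccc3)c(OCc3ccccc3)c1)O2
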